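## Retrosynthetic overview

1. The strategy rests on the carbocycle of coumarin A. O1 on C8a and the ether oxygen on C7 are meta to each other, the coumarin B aryl group sits on C6, and carbon C4 sits on C4a. This is the pattern of a 5-aryl-2,4-dihydroxybenzoate. It divides into a four-carbon diene (C6-C7-C8-C8a, aryl on C6, oxygen on C7 and C8a) and an alkynoate (C5, C4a and the carboxyl carbon C4).
2. The pyranone of ring C is cut by a Perkin-type condensation of an O7-acetic acid with 2,4-dihydroxybenzaldehyde. The pyranones of A and B are cut together by a double Wittig olefination/lactonisation of a bis-salicylaldehyde.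
3. The ring B aldehyde comes from formylation of the 2,6-dimethoxyphenyl unit. The biaryl bond C6(A)-C8(B) is never made by coupling, because it is the benzylic C-aryl bond of 2-(2,6-dimethoxyphenyl)acetic acid.
4. Rings form in this order: benzene of A (step 5), pyranones of A and B together (step 11), pyranone of C (step 14). The benzene rings of B and C are purchased.

Key step: step 5

Assumption: the target SMILES has no stereocentre and no descriptor for the C6(A)-C8(B) axis, so the axis is treated as stereochemically undefined (racemic if rotation is slow).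

## Route

Step 1
Reactants: 1 2-(2,6-dimethoxyphenyl)acetic acid; 2 Meldrum's acid (2,2-dimethyl-1,3-dioxane-4,6-dione)
Product: 3 5-[2-(2,6-dimethoxyphenyl)-1-hydroxyethylidene]-2,2-dimethyl-1,3-dioxane-4,6-dione
Conditions: DCC, DMAP, CH2Cl2, 0 °C → rt
Reagents that add atoms: none
Why: This is a carbodiimide-mediated C-acylation of Meldrum's acid, in which the DMAP-activated acyl group is taken up by the very acidic C5 position and the product rests as its stable enol.

Step 2
Reactants: 3 acyl Meldrum's acid
Product: 4 methyl 4-(2,6-dimethoxyphenyl)-3-oxobutanoate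
Conditions: MeOH, reflux
Reagents that add atoms: methanol, CO
Why: This is the alcoholysis of an acyl Meldrum's acid, in which thermal fragmentation gives an acylketene that methanol traps as the beta-keto ester.

Step 3
Reactants: 4 methyl 4-(2,6-dimethoxyphenyl)-3-oxobutanoate
Product: 5 methyl 4-(2,6-dimethoxyphenyl)-3-(trimethylsilyloxy)but-2-enoate (E/Z mixture, geometry lost in step 4)
Conditions: Et3N, TMSCl, toluene, rt
Reagents that add atoms: chlorotrimethylsilane, C[Si](C)(C)Cl
Why: In this soft enolisation and O-silylation of a beta-keto ester, only the C2-H between the two carbonyl groups is acidic enough for Et3N, so the enol ether forms towards the ester and the benzylic CH2 is kept for the next deprotonation.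

Step 4
Reactants: 5 mono silyl enol ether
Product: 6 (1Z,3Z)-4-(2,6-dimethoxyphenyl)-1-methoxy-1,3-bis(trimethylsilyloxy)buta-1,3-diene (used crude under argon)
Conditions: LDA, THF, −78 °C; TMSCl, −78 °C → rt
Reagents that add atoms: chlorotrimethylsilane, C[Si](C)(C)Cl
Why: This is the Chan-type diene synthesis by gamma-deprotonation of the vinylogous ester at the benzylic position and O-silylation of the dienolate, and allylic 1,3-strain should place the aryl group anti to C2, which is the 3Z geometry.

Step 5
Reactants: 6 4-aryl bis(silyloxy) diene; 7 methyl propiolate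
Product: 10 methyl 5-(2,6-dimethoxyphenyl)-2,4-dihydroxybenzoate, via cyclohexadiene cycloadduct 8 (not isolated), via bis(trimethylsilyl) resorcylate 9 (not isolated)
Conditions: toluene, 110 °C (sealed tube); then 1 M HCl, THF, rt
Reagents that add atoms: none
Why: The two oxygen donors push electron density to the aryl-bearing terminus C4 of diene 6 while the ester polarises alkyne 7 towards its unsubstituted carbon, so a normal-electron-demand, strongly asynchronous Diels-Alder reaction should form C4(diene)-CH(alkyne) first (C5-C6 of coumarin A) and C1(diene)-C(CO2Me) second (C4a-C8a), giving 1,4-cyclohexadiene 8. In 8 the silyl methyl ketal carbon is doubly allylic and the C-H across the ring is doubly allylic and benzylic, so methanol is lost in a 1,4 sense to give arene 9, and dilute acid then removes both silyl groups. The closest known reaction type is the cycloaddition-aromatisation of 1-alkoxy-1,3-bis(silyloxy)buta-1,3-dienes with alkynoates, an established de novo synthesis of resorcylates. The single ring closed is the six-membered carbocycle of coumarin A, closed by an intermolecular [4+2] union of a four-carbon and a two-carbon unit rather than by cyclisation of a chain. The two sp3 carbons of 8 are erased on aromatisation, so no stereocentre has to be controlled. The step needs regioselectivity (5-aryl-2,4-dihydroxybenzoate, not the 2-aryl-3,5-dihydroxy isomer), which the matched polarity of the partners secures, and it needs an accessible s-cis conformer, which the 3Z geometry secures by placing the aryl group on the outer position of the diene terminus.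

Step 6
Reactants: 10 methyl 5-(2,6-dimethoxyphenyl)-2,4-dihydroxybenzoate
Product: 11 methyl 2,4-bis(benzyloxy)-5-(2,6-dimethoxyphenyl)benzoate
Conditions: BnBr, K2CO3, DMF, 60 °C
Reagents that add atoms: benzyl bromide, BrCc1ccccc1
Why: In this Williamson ether synthesis, excess halide and warming in DMF also alkylate the ester-chelated 2-OH, and masking both phenols allows the reduction and keeps ring A inert in the later formylation.

Step 7
Reactants: 11 bis(benzyl) ether ester
Product: 12 [2,4-bis(benzyloxy)-5-(2,6-dimethoxyphenyl)phenyl]methanol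
Conditions: LiAlH4, THF, 0 °C → rt
Reagents that add atoms: none
Why: This is a hydride reduction of an aromatic ester to the benzylic alcohol, and the aryl methyl and benzyl ethers are inert to LiAlH4.

Step 8
Reactants: 12 benzylic alcohol
Product: 13 2,4-bis(benzyloxy)-5-(2,6-dimethoxyphenyl)benzaldehyde
Conditions: MnO2, CH2Cl2, rt
Reagents that add atoms: none
Why: This is a selective oxidation of an electron-rich benzylic alcohol with activated MnO2, which stops at the aldehyde.

Step 9
Reactants: 13 2,4-bis(benzyloxy)-5-(2,6-dimethoxyphenyl)benzaldehyde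
Product: 15 3-[2,4-bis(benzyloxy)-5-formylphenyl]-2,4-dimethoxybenzaldehyde, via aryl iminium chloride 14 (not isolated)
Conditions: POCl3, DMF, 0 → 70 °C; then ice-water
Reagents that add atoms: N,N-dimethylformamide, CN(C)C=O; water, O
Why: In this Vilsmeier-Haack formylation the weak chloroiminium electrophile should attack only ring B, at one of its two equivalent positions ortho to one methoxy group and para to the other, because ring A is deactivated by its formyl group and its only free activated site lies between two benzyloxy groups; these conditions also spare benzyl ethers.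

Step 10
Reactants: 15 protected dialdehyde
Product: 16 3-(5-formyl-2,4-dihydroxyphenyl)-2-hydroxy-4-methoxybenzaldehyde
Conditions: BCl3, pentamethylbenzene, CH2Cl2, −78 → 0 °C; then H2O
Reagents that add atoms: none
Why: In this Lewis-acid ether cleavage BCl3 removes both benzyl groups with pentamethylbenzene as cation scavenger, and through the formyl chelate it removes only the twisted methoxy group ortho to the ring B aldehyde, whereas the non-chelating 4-methoxy group should survive at or below 0 °C.

Step 11
Reactants: 16 trihydroxy dialdehyde; 17 ethyl (triphenylphosphoranylidene)acetate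
Product: 19 7-hydroxy-6-(7-methoxy-2-oxo-2H-chromen-8-yl)-2H-chromen-2-one, via bis-cinnamate 18 (not isolated)
Conditions: 17 (2.5 equiv), N,N-diethylaniline, reflux (ca. 215 °C)
Reagents that add atoms: none
Why: This is a double Wittig olefination of free salicylaldehydes with a stabilised ylide, followed at this temperature by E to Z isomerisation and lactonisation, which is the standard one-pot route from salicylaldehydes to 3,4-unsubstituted coumarins and is tolerated by a free para hydroxyl group.

Step 12
Reactants: 19 bis-coumarin phenol; 20 tert-butyl bromoacetate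
Product: 21 tert-butyl 2-{[6-(7-methoxy-2-oxo-2H-chromen-8-yl)-2-oxo-2H-chromen-7-yl]oxy}acetate
Conditions: K2CO3, DMF, rt
Reagents that add atoms: none
Why: This Williamson ether synthesis raises no chemoselectivity question, because after the double lactonisation the O7-H of coumarin A is the only free hydroxyl group, and dry carbonate at room temperature leaves the lactones closed.

Step 13
Reactants: 21 tert-butyl ester
Product: 22 2-{[6-(7-methoxy-2-oxo-2H-chromen-8-yl)-2-oxo-2H-chromen-7-yl]oxy}acetic acid
Conditions: TFA, CH2Cl2, rt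
Reagents that add atoms: none
Why: Acidolysis of the tert-butyl ester through the tert-butyl cation frees the acid without the aqueous base that would open the coumarin lactones.

Step 14
Reactants: 22 aryloxyacetic acid; 23 2,4-dihydroxybenzaldehyde
Product: 25 3-{[6-(7-methoxy-2-oxo-2H-chromen-8-yl)-2-oxo-2H-chromen-7-yl]oxy}-2-oxo-2H-chromen-7-yl acetate, via salicylaldehyde ester 24 (not isolated)
Conditions: Ac2O, Et3N, 120 °C
Reagents that add atoms: acetic anhydride, CC(=O)OC(C)=O
Why: In this Perkin (Oglialoro-type) condensation the mixed anhydride of 22 acylates the ortho hydroxyl group, the activated OCH2 carbon adds to the formyl group, and dehydration closes the 3-aryloxycoumarin, the known route to 3-(coumarin-7-yloxy)coumarins, while the remote hydroxyl group is acetylated.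

Step 15
Reactants: 25 tricoumarin methyl ether acetate
Product: 27 7-hydroxy-3-{[6-(7-hydroxy-2-oxo-2H-chromen-8-yl)-2-oxo-2H-chromen-7-yl]oxy}-2H-chromen-2-one (CNP0215289.0), via ring B phenol acetate 26 (not isolated)
Conditions: BBr3 (excess), CH2Cl2, −78 °C → rt; then MeOH, 50 °C
Reagents that add atoms: none
Why: BBr3 demethylation cleaves the only sp3 C-O ether bond (the A-O-C bridge joins two sp2 carbons and cannot be attacked), and the HBr/MeOH produced on quenching removes the phenolic acetate by acid-catalysed transesterification, conditions under which coumarin lactones stay closed.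

## Compound list

1 | 2-(2,6-dimethoxyphenyl)acetic acid | COc1cccc(OC)c1CC(=O)O | starting material
2 | Meldrum's acid | CC1(C)OC(=O)CC(=O)O1 | starting material
3 | 5-[2-(2,6-dimethoxyphenyl)-1-hydroxyethylidene]-2,2-dimethyl-1,3-dioxane-4,6-dione | COc1cccc(OC)c1CC(O)=C1C(=O)OC(C)(C)OC1=O | intermediate
4 | methyl 4-(2,6-dimethoxyphenyl)-3-oxobutanoate | COC(=O)CC(=O)Cc1c(OC)cccc1OC | intermediate
5 | methyl 4-(2,6-dimethoxyphenyl)-3-(trimethylsilyloxy)but-2-enoate (E/Z mixture) | COC(=O)C=C(Cc1c(OC)cccc1OC)O[Si](C)(C)C | intermediate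
6 | (1Z,3Z)-4-(2,6-dimethoxyphenyl)-1-methoxy-1,3-bis(trimethylsilyloxy)buta-1,3-diene | CO/C(O[Si](C)(C)C)=C/C(O[Si](C)(C)C)=C/c1c(OC)cccc1OC | intermediate
7 | methyl propiolate | C#CC(=O)OC | starting material
8 | methyl 3-(2,6-dimethoxyphenyl)-6-methoxy-4,6-bis(trimethylsilyloxy)cyclohexa-1,4-diene-1-carboxylate (transient, configuration at C3 and C6 without consequence) | COC(=O)C1=CC(c2c(OC)cccc2OC)C(O[Si](C)(C)C)=CC1(OC)O[Si](C)(C)C | intermediate
9 | methyl 5-(2,6-dimethoxyphenyl)-2,4-bis(trimethylsilyloxy)benzoate | COC(=O)c1cc(-c2c(OC)cccc2OC)c(O[Si](C)(C)C)cc1O[Si](C)(C)C | intermediate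
10 | methyl 5-(2,6-dimethoxyphenyl)-2,4-dihydroxybenzoate | COC(=O)c1cc(-c2c(OC)cccc2OC)c(O)cc1O | intermediate
11 | methyl 2,4-bis(benzyloxy)-5-(2,6-dimethoxyphenyl)benzoate | COC(=O)c1cc(-c2c(OC)cccc2OC)c(OCc2ccccc2)cc1OCc1ccccc1 | intermediate
12 | [2,4-bis(benzyloxy)-5-(2,6-dimethoxyphenyl)phenyl]methanol | OCc1cc(-c2c(OC)cccc2OC)c(OCc2ccccc2)cc1OCc1ccccc1 | intermediate
13 | 2,4-bis(benzyloxy)-5-(2,6-dimethoxyphenyl)benzaldehyde | O=Cc1cc(-c2c(OC)cccc2OC)c(OCc2ccccc2)cc1OCc1ccccc1 | intermediate
14 | {3-[2,4-bis(benzyloxy)-5-formylphenyl]-2,4-dimethoxybenzylidene}dimethyliminium chloride | C[N+](C)=Cc1ccc(OC)c(-c2cc(C=O)c(OCc3ccccc3)cc2OCc2ccccc2)c1OC.[Cl-] | intermediate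
15 | 3-[2,4-bis(benzyloxy)-5-formylphenyl]-2,4-dimethoxybenzaldehyde | COc1ccc(C=O)c(OC)c1-c1cc(C=O)c(OCc2ccccc2)cc1OCc1ccccc1 | intermediate
16 | 3-(5-formyl-2,4-dihydroxyphenyl)-2-hydroxy-4-methoxybenzaldehyde | COc1ccc(C=O)c(O)c1-c1cc(C=O)c(O)cc1O | intermediate
17 | ethyl (triphenylphosphoranylidene)acetate | CCOC(=O)C=P(c1ccccc1)(c1ccccc1)c1ccccc1 | starting material
18 | ethyl (E)-3-{3-[5-((E)-3-ethoxy-3-oxoprop-1-enyl)-2,4-dihydroxyphenyl]-2-hydroxy-4-methoxyphenyl}acrylate | CCOC(=O)/C=C/c1cc(-c2c(OC)ccc(/C=C/C(=O)OCC)c2O)c(O)cc1O | intermediate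
19 | 7-hydroxy-6-(7-methoxy-2-oxo-2H-chromen-8-yl)-2H-chromen-2-one | O=c1ccc2cc(-c3c(OC)ccc4ccc(=O)oc34)c(O)cc2o1 | intermediate
20 | tert-butyl bromoacetate | CC(C)(C)OC(=O)CBr | starting material
21 | tert-butyl 2-{[6-(7-methoxy-2-oxo-2H-chromen-8-yl)-2-oxo-2H-chromen-7-yl]oxy}acetate | CC(C)(C)OC(=O)COc1cc2oc(=O)ccc2cc1-c1c(OC)ccc2ccc(=O)oc12 | intermediate
22 | 2-{[6-(7-methoxy-2-oxo-2H-chromen-8-yl)-2-oxo-2H-chromen-7-yl]oxy}acetic acid | O=C(O)COc1cc2oc(=O)ccc2cc1-c1c(OC)ccc2ccc(=O)oc12 | intermediate
23 | 2,4-dihydroxybenzaldehyde | O=Cc1ccc(O)cc1O | starting material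
24 | 5-acetoxy-2-formylphenyl 2-{[6-(7-methoxy-2-oxo-2H-chromen-8-yl)-2-oxo-2H-chromen-7-yl]oxy}acetate | CC(=O)Oc1ccc(C=O)c(OC(=O)COc2cc3oc(=O)ccc3cc2-c2c(OC)ccc3ccc(=O)oc23)c1 | intermediate
25 | 3-{[6-(7-methoxy-2-oxo-2H-chromen-8-yl)-2-oxo-2H-chromen-7-yl]oxy}-2-oxo-2H-chromen-7-yl acetate | CC(=O)Oc1ccc2cc(Oc3cc4oc(=O)ccc4cc3-c3c(OC)ccc4ccc(=O)oc34)c(=O)oc2c1 | intermediate
26 | 3-{[6-(7-hydroxy-2-oxo-2H-chromen-8-yl)-2-oxo-2H-chromen-7-yl]oxy}-2-oxo-2H-chromen-7-yl acetate | CC(=O)Oc1ccc2cc(Oc3cc4oc(=O)ccc4cc3-c3c(O)ccc4ccc(=O)oc34)c(=O)oc2c1 | intermediate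
27 | 7-hydroxy-3-{[6-(7-hydroxy-2-oxo-2H-chromen-8-yl)-2-oxo-2H-chromen-7-yl]oxy}-2H-chromen-2-one (CNP0215289.0) | O=c1ccc2cc(-c3c(O)ccc4ccc(=O)oc34)c(Oc3cc4ccc(O)cc4oc3=O)cc2o1 | target

## Step count and risks

Total step count: 15. Longest linear sequence: 15 steps (1 → 27).

**Step 5 (key cycloaddition).**
- Risk: the two ortho methoxy groups of the twisted aryl ring shield both faces of the diene terminus that must lead bond formation. Cycloaddition may therefore be outrun by thermal silyl migration, adventitious hydrolysis of the diene, or simple conjugate addition without ring closure.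
- Fallback: this route sets out from 23 and returns at 13, replacing steps 1 to 8 with a cross-coupling construction of the biaryl bond. Bromination of 23 (Br2, AcOH, rt) should give 5-bromo-2,4-dihydroxybenzaldehyde F1. Double benzylation (BnBr, K2CO3, DMF) should give 2,4-bis(benzyloxy)-5-bromobenzaldehyde F2. Suzuki-Miyaura coupling of F2 with commercial 2,6-dimethoxyphenylboronic acid (Pd(OAc)2, SPhos, K3PO4, toluene/H2O, 100 °C) should then give 13.

**Step 14 (Perkin closure of ring C).**
- Risk: enolisation of the bulky aryloxyacetyl unit may be slower than condensation of acetic anhydride itself with the aldehyde. Prolonged heating may also erode the acid by decarboxylative breakdown of its mixed anhydride.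
- Fallback: this route sets out from 22 and returns at 27. It separates acylation from C-C bond formation and uses a pre-masked aldehyde without any anhydride. Esterification of 22 with commercial 2-hydroxy-4-methoxybenzaldehyde (EDC·HCl, DMAP, CH2Cl2) should give 2-formyl-5-methoxyphenyl 2-{[6-(7-methoxy-2-oxo-2H-chromen-8-yl)-2-oxo-2H-chromen-7-yl]oxy}acetate F6. Intramolecular aldol condensation (DBU, MeCN, rt → 60 °C) should give 7-methoxy-3-{[6-(7-methoxy-2-oxo-2H-chromen-8-yl)-2-oxo-2H-chromen-7-yl]oxy}-2H-chromen-2-one F7. Double demethylation of F7 with BBr3 (CH2Cl2, −78 °C → rt) should give 27 directly.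

**Step 9 (formylation of ring B).**
- Risk: electrophilic substitution may be sluggish, because the group on the biaryl carbon crowds both methoxy donors. The heating then required may cause partial loss of the benzyl ether ortho to the ring A formyl group.
- Fallback: this route sets out from 11 and returns at 15, replacing steps 7 to 9 with halogenation and metalation-formylation. Bromination of 11 on the more electron-rich ring B (NBS, MeCN, 0 °C) should give methyl 2,4-bis(benzyloxy)-5-(3-bromo-2,6-dimethoxyphenyl)benzoate F3. Reduction (DIBAL-H, CH2Cl2, −78 → 0 °C) should give [2,4-bis(benzyloxy)-5-(3-bromo-2,6-dimethoxyphenyl)phenyl]methanol F4. Deprotonation and bromine-lithium exchange (n-BuLi, 2.2 equiv, THF, −78 °C) followed by DMF should give 3-[2,4-bis(benzyloxy)-5-(hydroxymethyl)phenyl]-2,4-dimethoxybenzaldehyde F5. Oxidation of F5 with MnO2 (CH2Cl2, rt) should give 15.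

## Further compounds

F1 | step 5 | 5-bromo-2,4-dihydroxybenzaldehyde | O=Cc1cc(Br)c(O)cc1O
F2 | step 5 | 2,4-bis(benzyloxy)-5-bromobenzaldehyde | O=Cc1cc(Br)c(OCc2ccccc2)cc1OCc1ccccc1
F3 | step 9 | methyl 2,4-bis(benzyloxy)-5-(3-bromo-2,6-dimethoxyphenyl)benzoate | COC(=O)c1cc(-c2c(OC)ccc(Br)c2OC)c(OCc2ccccc2)cc1OCc1ccccc1
F4 | step 9 | [2,4-bis(benzyloxy)-5-(3-bromo-2,6-dimethoxyphenyl)phenyl]methanol | OCc1cc(-c2c(OC)ccc(Br)c2OC)c(OCc2ccccc2)cc1OCc1ccccc1
F5 | step 9 | 3-[2,4-bis(benzyloxy)-5-(hydroxymethyl)phenyl]-2,4-dimethoxybenzaldehyde | OCc1cc(-c2c(OC)ccc(C=O)c2OC)c(OCc2ccccc2)cc1OCc1ccccc1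
F6 | step 14 | 2-formyl-5-methoxyphenyl 2-{[6-(7-methoxy-2-oxo-2H-chromen-8-yl)-2-oxo-2H-chromen-7-yl]oxy}acetate | COc1ccc(C=O)c(OC(=O)COc2cc3oc(=O)ccc3cc2-c2c(OC)ccc3ccc(=O)oc23)c1
F7 | step 14 | 7-methoxy-3-{[6-(7-methoxy-2-oxo-2H-chromen-8-yl)-2-oxo-2H-chromen-7-yl]oxy}-2H-chromen-2-one | COc1ccc2cc(Oc3cc4oc(=O)ccc4cc3-c3c(OC)ccc4ccc(=O)oc34)c(=O)oc2c1
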